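Ring A is treated as a masked hexasubstituted phloroglucinol whose carbons are numbered 1 to 6: carbon 1 carries the CH2 link to cyclopentane ring B, carbons 2, 4 and 6 carry oxygen, carbon 3 methyl and carbon 5 the acyl group. Everything rests on disconnecting the bonds between carbons 1 and 2 and between carbons 5 and 6, so that one thermal cascade fuses a ring B siloxyalkyne with 3-ethoxy-4-methylcyclobutenone and delivers the arene with its three oxygens as free phenol, ethyl ether and silyl ether. The alkyne partner is the triisopropylsilyl ynol ether on the ring B methylene, its tertiary alcohol capped as triethylsilyl ether. Acylation, dearomatising prenylation at carbon 3 and deprotection follow.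

Key step: step 6

Assumption: the ligand antipodes written in steps 1 and 9 are taken to be those that give the isopropenyl-bearing carbon of ring B and the quaternary carbon of ring A as drawn; should either sense of induction prove opposite, the mirror-image ligand is used and nothing else changes.

Remark: in the target the tertiary hydroxyl of ring B is cis to the CH2 link and trans to the isopropenyl group, so an ester in that side chain would close a γ-lactone onto the alkoxide; the two-carbon unit is therefore carried as a propargyl group and the ynol ether is made by oxidation of its acetylide.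

Step 1
Reactants: 1 cyclopent-2-en-1-one; 2 3-bromoprop-1-yne
Product: 4 (2S,3R)-3-(prop-1-en-2-yl)-2-(prop-2-yn-1-yl)cyclopentan-1-one, via magnesium enolate 3 (not isolated)
Conditions: isopropenylmagnesium bromide, CuBr·SMe2 (5 mol %), (R)-1-[(S)-2-(diphenylphosphino)ferrocenyl]ethyldicyclohexylphosphine (6 mol %), t-BuOMe, −75 °C; then 2, DMPU, −75 → −20 °C
Reagents that add atoms: isopropenylmagnesium bromide, C=C(C)[Mg]Br
Why: Copper-catalysed asymmetric conjugate addition of the Grignard reagent under control of the chiral diphosphine should set the isopropenyl-bearing carbon (3R), and the regiodefined enolate 3 is then alkylated by the reactive propargylic bromide anti to the new isopropenyl group, which sets the adjacent carbon (2S) trans to it (three-component conjugate addition–enolate alkylation).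

Step 2
Reactants: 4 (2S,3R)-3-(prop-1-en-2-yl)-2-(prop-2-yn-1-yl)cyclopentan-1-one
Product: 5 (1R,2S,3R)-1-methyl-3-(prop-1-en-2-yl)-2-(prop-2-yn-1-yl)cyclopentan-1-ol
Conditions: MeMgBr, CeCl3, THF, −78 °C; aq. NH4Cl
Reagents that add atoms: methylmagnesium bromide, C[Mg]Br
Why: The organocerium reagent adds 1,2 without enolising the cyclopentanone and should approach the carbonyl face anti to the adjacent propargyl group (substrate control), which places methyl trans and the new tertiary hydroxyl cis to that side chain as in the target.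

Step 3
Reactants: 5 (1R,2S,3R)-1-methyl-3-(prop-1-en-2-yl)-2-(prop-2-yn-1-yl)cyclopentan-1-ol
Product: 6 triethyl{[(1R,2S,3R)-1-methyl-3-(prop-1-en-2-yl)-2-(prop-2-yn-1-yl)cyclopentyl]oxy}silane
Conditions: Et3SiOTf, 2,6-lutidine, CH2Cl2, −78 → 0 °C
Reagents that add atoms: triethylsilyl trifluoromethanesulfonate, CC[Si](CC)(CC)OS(=O)(=O)C(F)(F)F
Why: Silylation of a hindered tertiary alcohol with a silyl triflate and a non-nucleophilic base is standard, and the triethylsilyl ether tolerates the organolithium reagents, the heating and the mild electrophiles used later.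

Step 4
Reactants: 6 triethyl{[(1R,2S,3R)-1-methyl-3-(prop-1-en-2-yl)-2-(prop-2-yn-1-yl)cyclopentyl]oxy}silane
Product: 9 triethyl{[(1R,2S,3R)-1-methyl-3-(prop-1-en-2-yl)-2-{3-[(triisopropylsilyl)oxy]prop-2-yn-1-yl}cyclopentyl]oxy}silane, via lithium acetylide 7 (not isolated), via lithium ynolate 8 (not isolated)
Conditions: n-BuLi, THF, −78 °C; t-BuOOLi (from t-BuOOH and LiN(SiMe3)2), −78 → 0 °C; (i-Pr)3SiOTf, −78 °C
Reagents that add atoms: tert-butyl hydroperoxide, CC(C)(C)OO; triisopropylsilyl trifluoromethanesulfonate, CC(C)[Si](C(C)C)(C(C)C)OS(=O)(=O)C(F)(F)F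
Why: Oxidation of acetylide 7 by lithium tert-butyl peroxide (electrophilic oxygen transfer) gives ynolate 8, and the hindered silyl triflate reacts at oxygen to give the isolable triisopropylsilyl ynol ether, the standard preparation of siloxyalkynes from terminal alkynes.

Step 5
Reactants: 10 propanoyl chloride; 11 ethoxyethyne
Product: 13 3-ethoxy-4-methylcyclobut-2-en-1-one (racemic), via methylketene 12 (not isolated)
Conditions: Et3N, Et2O, 0 °C → rt (11 in excess)
Reagents that add atoms: none
Why: Dehydrochlorination of 10 gives methylketene 12, which undergoes [2+2] cycloaddition with the ynol ether with its unsubstituted alkyne carbon bonding to the ketene carbonyl carbon, the established route to 3-alkoxycyclobutenones; the single stereocentre is racemic and is erased in step 6.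

Step 6
Reactants: 9 triethyl{[(1R,2S,3R)-1-methyl-3-(prop-1-en-2-yl)-2-{3-[(triisopropylsilyl)oxy]prop-2-yn-1-yl}cyclopentyl]oxy}silane; 13 3-ethoxy-4-methylcyclobut-2-en-1-one
Product: 18 3-ethoxy-2-methyl-6-{[(1S,2R,5R)-2-methyl-5-(prop-1-en-2-yl)-2-(triethylsilyloxy)cyclopentyl]methyl}-5-(triisopropylsilyloxy)phenol, via vinylketene 14 (not isolated), via 4-vinylcyclobutenone 15 (not isolated), via dienylketene 16 (not isolated), via cyclohexa-2,4-dienone 17 (not isolated)
Conditions: toluene, 110 °C, sealed tube (13 in slight excess, added in portions)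
Reagents that add atoms: none
Why: On heating, 13 undergoes 4π electrocyclic ring opening (methyl turning outward) to vinylketene 14, whose ketene C=C adds across the siloxyalkyne in a polar stepwise [2+2] cycloaddition that joins the oxygen-free alkyne carbon (ring A carbon 1) to the ketene carbonyl carbon (carbon 2) and the silyloxy carbon (carbon 6) to the former ring CH (carbon 5), giving 15. A second, reversible 4π opening turns 15 into dienylketene 16, and ring A is then closed by a thermal disrotatory 6π electrocyclisation that makes the bond between carbons 2 and 3; enolisation of dienone 17 gives the phenol. The closest known reaction type is the Danheiser benzannulation of cyclobutenones with siloxyalkynes to resorcinol monosilyl ethers, applied here to a 3-alkoxycyclobutenone so that a third, differently capped oxygen (on carbon 4) is built in. No stereocentre is created, because the sp3 carbon of racemic 13 and the transient one of 17 both become aromatic carbon 3, and the three centres of ring B are not touched. Regiocontrol is needed and comes from polarity: the ynol ether is nucleophilic at the carbon remote from oxygen and the ketene is electrophilic at its carbonyl carbon, so the position of every ring A substituent is dictated by the bonding pattern and not by a choice between similar sites. Chemoselectivity is needed as well and comes from the much higher nucleophilicity of the siloxyalkyne than of the isopropenyl alkene toward 14, helped by the triethylsilyl cap on the tertiary hydroxyl, which would otherwise add to the ketene.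

Step 7
Reactants: 18 3-ethoxy-2-methyl-6-{[(1S,2R,5R)-2-methyl-5-(prop-1-en-2-yl)-2-(triethylsilyloxy)cyclopentyl]methyl}-5-(triisopropylsilyloxy)phenol
Product: 19 4-bromo-3-ethoxy-2-methyl-6-{[(1S,2R,5R)-2-methyl-5-(prop-1-en-2-yl)-2-(triethylsilyloxy)cyclopentyl]methyl}-5-(triisopropylsilyloxy)phenol (bromine on ring A carbon 5)
Conditions: NBS, CH2Cl2, −78 → −40 °C, dark
Reagents that add atoms: N-bromosuccinimide, O=C1CCC(=O)N1Br
Why: Electrophilic aromatic bromination takes the only unsubstituted ring A position, carbon 5, which is para to the free phenol and ortho to two oxygen substituents, far faster than the reagent attacks the isolated alkene at low temperature in the dark.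

Step 8
Reactants: 19 4-bromo-3-ethoxy-2-methyl-6-{[(1S,2R,5R)-2-methyl-5-(prop-1-en-2-yl)-2-(triethylsilyloxy)cyclopentyl]methyl}-5-(triisopropylsilyloxy)phenol
Product: 22 1-[2-ethoxy-4-hydroxy-3-methyl-5-{[(1S,2R,5R)-2-methyl-5-(prop-1-en-2-yl)-2-(triethylsilyloxy)cyclopentyl]methyl}-6-(triisopropylsilyloxy)phenyl]-2-methylpropan-1-one, via dilithiated arene 20 (not isolated), via tetrahedral adduct 21 (not isolated)
Conditions: t-BuLi (3.1 equiv), THF, −78 °C; then i-PrC(O)N(OMe)Me, −78 → −30 °C; aq. NH4Cl
Reagents that add atoms: N-methoxy-N-methyl-2-methylpropanamide, CC(C)C(=O)N(C)OC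
Why: Deprotonation of the phenol and bromine–lithium exchange give aryllithium 20, which adds once to the amide (Weinreb ketone synthesis) because the chelated adduct 21 releases the ketone only on work-up, while the bulk of the triisopropylsilyl group and the low temperature hold back anionic silyl migration from oxygen to carbon.

Step 9
Reactants: 22 1-[2-ethoxy-4-hydroxy-3-methyl-5-{[(1S,2R,5R)-2-methyl-5-(prop-1-en-2-yl)-2-(triethylsilyloxy)cyclopentyl]methyl}-6-(triisopropylsilyloxy)phenyl]-2-methylpropan-1-one
Product: 23 (6S)-5-ethoxy-6-methyl-6-(3-methylbut-2-en-1-yl)-4-(2-methylpropanoyl)-2-{[(1S,2R,5R)-2-methyl-5-(prop-1-en-2-yl)-2-(triethylsilyloxy)cyclopentyl]methyl}-3-(triisopropylsilyloxy)cyclohexa-2,4-dien-1-one (quaternary ring A carbon arranged as in the target)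
Conditions: Pd2(dba)3 (2.5 mol %), (R,R)-N,N'-bis[2-(diphenylphosphino)benzoyl]cyclohexane-1,2-diamine (7.5 mol %), prenyl acetate, Cs2CO3, THF, 0 °C → rt
Reagents that add atoms: 3-methylbut-2-en-1-yl acetate (prenyl acetate), CC(C)=CCOC(C)=O
Why: In this dearomatising Tsuji–Trost allylation the π-prenyl complex formed from zerovalent palladium is attacked at its unsubstituted terminus by the methyl-bearing ring A carbon 3 of the phenoxide, since carbon 1 is screened by its branched side chain and the flanking triisopropylsilyl ether (kept on the carbon 6 oxygen for this purpose) and carbon 5 by the acyl group, and the chiral pocket of the diphosphine should select the face of carbon 3 (catalyst control, ring B being too remote to bias it), which sets the quaternary centre.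

Step 10
Reactants: 23 (6S)-5-ethoxy-6-methyl-6-(3-methylbut-2-en-1-yl)-4-(2-methylpropanoyl)-2-{[(1S,2R,5R)-2-methyl-5-(prop-1-en-2-yl)-2-(triethylsilyloxy)cyclopentyl]methyl}-3-(triisopropylsilyloxy)cyclohexa-2,4-dien-1-one
Product: 24 (4R)-3-ethoxy-5-hydroxy-6-{[(1S,2R,5R)-2-hydroxy-2-methyl-5-(prop-1-en-2-yl)cyclopentyl]methyl}-4-methyl-4-(3-methylbut-2-en-1-yl)-2-(2-methylpropanoyl)cyclohexa-2,5-dien-1-one
Conditions: Bu4NF, THF, 0 °C → rt; pH 5 phosphate buffer
Reagents that add atoms: none
Why: Fluoride cleaves the vinylogous silyl ester on the carbon 6 oxygen at once and the tertiary triethylsilyl ether on longer exposure, while the ethyl vinylogous ester, the quaternary ring A centre and the alkenes are inert to these conditions.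

Step 11
Reactants: 24 (4R)-3-ethoxy-5-hydroxy-6-{[(1S,2R,5R)-2-hydroxy-2-methyl-5-(prop-1-en-2-yl)cyclopentyl]methyl}-4-methyl-4-(3-methylbut-2-en-1-yl)-2-(2-methylpropanoyl)cyclohexa-2,5-dien-1-one
Product: 25 (6R)-3,5-dihydroxy-4-{[(1S,2R,5R)-2-hydroxy-2-methyl-5-(prop-1-en-2-yl)cyclopentyl]methyl}-6-methyl-6-(3-methylbut-2-en-1-yl)-2-(2-methylpropanoyl)cyclohexa-2,4-dien-1-one (target)
Conditions: LiCl, DMSO, 130 °C; aq. NaH2PO4
Reagents that add atoms: none
Why: Chloride dealkylates the vinylogous ethyl ester on the carbon 4 oxygen by SN2 attack on the ethyl group (Krapcho-type cleavage), the leaving group being the well-stabilised enolate of the acyl trione, and mildly acidic work-up should give the target as its enol tautomer without touching the quaternary ring A centre or ring B.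

Compound list
1 | cyclopent-2-en-1-one | O=C1C=CCC1 | starting material
2 | 3-bromoprop-1-yne (propargyl bromide) | C#CCBr | starting material
3 | bromomagnesium (3R)-3-(prop-1-en-2-yl)cyclopent-1-en-1-olate | C=C(C)[C@@H]1CCC(O[Mg]Br)=C1 | intermediate (not isolated)
4 | (2S,3R)-3-(prop-1-en-2-yl)-2-(prop-2-yn-1-yl)cyclopentan-1-one | C=C(C)[C@@H]1CCC(=O)[C@H]1CC#C | intermediate
5 | (1R,2S,3R)-1-methyl-3-(prop-1-en-2-yl)-2-(prop-2-yn-1-yl)cyclopentan-1-ol | C=C(C)[C@@H]1CC[C@@](C)(O)[C@H]1CC#C | intermediate
6 | triethyl{[(1R,2S,3R)-1-methyl-3-(prop-1-en-2-yl)-2-(prop-2-yn-1-yl)cyclopentyl]oxy}silane | C=C(C)[C@@H]1CC[C@@](C)(O[Si](CC)(CC)CC)[C@H]1CC#C | intermediate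
7 | lithium acetylide of 6 | C=C(C)[C@@H]1CC[C@@](C)(O[Si](CC)(CC)CC)[C@H]1CC#C[Li] | intermediate (not isolated)
8 | lithium ynolate derived from 7 | C=C(C)[C@@H]1CC[C@@](C)(O[Si](CC)(CC)CC)[C@H]1CC#CO[Li] | intermediate (not isolated)
9 | triethyl{[(1R,2S,3R)-1-methyl-3-(prop-1-en-2-yl)-2-{3-[(triisopropylsilyl)oxy]prop-2-yn-1-yl}cyclopentyl]oxy}silane (siloxyalkyne) | C=C(C)[C@@H]1CC[C@@](C)(O[Si](CC)(CC)CC)[C@H]1CC#CO[Si](C(C)C)(C(C)C)C(C)C | intermediate
10 | propanoyl chloride | CCC(=O)Cl | starting material
11 | ethoxyethyne | CCOC#C | starting material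
12 | methylketene (prop-1-en-1-one) | CC=C=O | intermediate (not isolated)
13 | 3-ethoxy-4-methylcyclobut-2-en-1-one (racemic) | CCOC1=CC(=O)C1C | intermediate
14 | (Z)-3-ethoxypenta-1,3-dien-1-one (vinylketene) | C/C=C(OCC)/C=C=O | intermediate (not isolated)
15 | 4-[(Z)-1-ethoxyprop-1-en-1-yl]-2-{[ring B]methyl}-3-(triisopropylsilyloxy)cyclobut-2-en-1-one (ring carbon 4 unassigned) | C=C(C)[C@@H]1CC[C@@](C)(O[Si](CC)(CC)CC)[C@H]1CC1=C(O[Si](C(C)C)(C(C)C)C(C)C)C(/C(OCC)=C/C)C1=O | intermediate (not isolated)
16 | (3E,5Z)-5-ethoxy-2-{[ring B]methyl}-3-(triisopropylsilyloxy)hepta-1,3,5-trien-1-one (dienylketene) | C=C(C)[C@@H]1CC[C@@](C)(O[Si](CC)(CC)CC)[C@H]1CC(=C=O)/C(O[Si](C(C)C)(C(C)C)C(C)C)=C\C(OCC)=C\C | intermediate (not isolated)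
17 | 5-ethoxy-6-methyl-2-{[ring B]methyl}-3-(triisopropylsilyloxy)cyclohexa-2,4-dien-1-one (carbon 6 unassigned) | C=C(C)[C@@H]1CC[C@@](C)(O[Si](CC)(CC)CC)[C@H]1CC1=C(O[Si](C(C)C)(C(C)C)C(C)C)C=C(OCC)C(C)C1=O | intermediate (not isolated)
18 | 3-ethoxy-2-methyl-6-{[(1S,2R,5R)-2-methyl-5-(prop-1-en-2-yl)-2-(triethylsilyloxy)cyclopentyl]methyl}-5-(triisopropylsilyloxy)phenol | C=C(C)[C@@H]1CC[C@@](C)(O[Si](CC)(CC)CC)[C@H]1Cc1c(O)c(C)c(OCC)cc1O[Si](C(C)C)(C(C)C)C(C)C | intermediate
19 | 4-bromo derivative of 18 (bromine on ring A carbon 5) | C=C(C)[C@@H]1CC[C@@](C)(O[Si](CC)(CC)CC)[C@H]1Cc1c(O)c(C)c(OCC)c(Br)c1O[Si](C(C)C)(C(C)C)C(C)C | intermediate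
20 | dilithiated arene (lithium phenoxide on ring A carbon 2, carbon–lithium bond at ring A carbon 5) | C=C(C)[C@@H]1CC[C@@](C)(O[Si](CC)(CC)CC)[C@H]1Cc1c(O[Li])c(C)c(OCC)c([Li])c1O[Si](C(C)C)(C(C)C)C(C)C | intermediate (not isolated)
21 | tetrahedral lithium N-methoxy-N-methyl hemiaminal adduct at ring A carbon 5 (new carbon unassigned) | C=C(C)[C@@H]1CC[C@@](C)(O[Si](CC)(CC)CC)[C@H]1Cc1c(O[Li])c(C)c(OCC)c(C(O[Li])(N(C)OC)C(C)C)c1O[Si](C(C)C)(C(C)C)C(C)C | intermediate (not isolated)
22 | 1-[2-ethoxy-4-hydroxy-3-methyl-5-{[(1S,2R,5R)-2-methyl-5-(prop-1-en-2-yl)-2-(triethylsilyloxy)cyclopentyl]methyl}-6-(triisopropylsilyloxy)phenyl]-2-methylpropan-1-one | C=C(C)[C@@H]1CC[C@@](C)(O[Si](CC)(CC)CC)[C@H]1Cc1c(O)c(C)c(OCC)c(C(=O)C(C)C)c1O[Si](C(C)C)(C(C)C)C(C)C | intermediate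
23 | (6S)-5-ethoxy-6-methyl-6-(3-methylbut-2-en-1-yl)-4-(2-methylpropanoyl)-2-{[(1S,2R,5R)-2-methyl-5-(prop-1-en-2-yl)-2-(triethylsilyloxy)cyclopentyl]methyl}-3-(triisopropylsilyloxy)cyclohexa-2,4-dien-1-one | C=C(C)[C@@H]1CC[C@@](C)(O[Si](CC)(CC)CC)[C@H]1CC1=C(O[Si](C(C)C)(C(C)C)C(C)C)C(C(=O)C(C)C)=C(OCC)[C@](C)(CC=C(C)C)C1=O | intermediate
24 | (4R)-3-ethoxy-5-hydroxy-6-{[(1S,2R,5R)-2-hydroxy-2-methyl-5-(prop-1-en-2-yl)cyclopentyl]methyl}-4-methyl-4-(3-methylbut-2-en-1-yl)-2-(2-methylpropanoyl)cyclohexa-2,5-dien-1-one | C=C(C)[C@@H]1CC[C@@](C)(O)[C@H]1CC1=C(O)[C@@](C)(CC=C(C)C)C(OCC)=C(C(=O)C(C)C)C1=O | intermediate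
25 | (6R)-3,5-dihydroxy-4-{[(1S,2R,5R)-2-hydroxy-2-methyl-5-(prop-1-en-2-yl)cyclopentyl]methyl}-6-methyl-6-(3-methylbut-2-en-1-yl)-2-(2-methylpropanoyl)cyclohexa-2,4-dien-1-one | C=C(C)[C@@H]1CC[C@@](C)(O)[C@H]1CC1=C(O)[C@@](C)(CC=C(C)C)C(=O)C(C(=O)C(C)C)=C1O | target

In 15–17, "ring B" stands for the (1S,2R,5R)-2-methyl-5-(prop-1-en-2-yl)-2-(triethylsilyloxy)cyclopentyl group.

Total step count: 11. Longest linear sequence: 10 steps (steps 1–4 and 6–11; step 5 is a one-step branch).

Steps most likely to fail

1. Step 6 (key step). The alkoxy-stabilised cyclobutenone may open only at temperatures at which the siloxyalkyne is lost by desilylation or at which the vinylketene is diverted into dimerisation and acylation of the product phenol. The fallback sets out from 9 and returns at 18, generating the same vinylketene from an acyclic precursor at ambient temperature. Commercial ethyl 3-oxopentanoate is O-ethylated with triethyl orthoformate and catalytic H2SO4 to ethyl (E)-3-ethoxypent-2-enoate F1. F1 is saponified (KOH, aqueous ethanol, then careful acidification with HCl) to (E)-3-ethoxypent-2-enoic acid F2, and F2 is converted with oxalyl chloride into (E)-3-ethoxypent-2-enoyl chloride F3. Slow addition of F3 to 9 and Et3N in toluene at room temperature effects 1,4-dehydrochlorination to vinylketene 14, which is captured by the siloxyalkyne as it forms. Gentle warming (about 80 °C) then carries 15 through 16 and 17 to 18, so no stabilised four-membered ring has to be opened at high temperature.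

2. Step 9. The prenyl group may be delivered to oxygen or to the side-chain-bearing ring A carbon 1 instead of the methyl-bearing carbon 3, or the catalyst may discriminate the two faces of carbon 3 poorly so that both epimers at that centre form. The fallback sets out from 22 and returns at 23. The phenol is converted with NaH in toluene into its sodium phenoxide F4 and alkylated with prenyl bromide in that non-polar medium, where the contact ion pair steers the allylic halide to the ortho carbon (the classical dearomatising C-alkylation of 2,6-disubstituted phenoxides; carbon 1 stays screened by the silyl ether). This gives 23 together with the quaternary-centre epimer of 23 F5; because ring B makes the two diastereomers, 23 would be isolated by preparative HPLC.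

3. Step 1. Face selection may be weak with an alkenyl Grignard reagent, 1,2-addition may compete, and proton exchange of the cyclopentanone enolate may lead to over-alkylation or loss of regiochemistry. The fallback sets out from 1 and returns at 4, using a softer organometallic and separating the two bond formations. Diisopropenylzinc (from isopropenylmagnesium bromide and ZnCl2, salts removed with 1,4-dioxane) is added to 1 under Cu(OTf)2 and O,O'-(1,1'-binaphthyl-2,2'-diyl)-N,N-bis(1-phenylethyl)phosphoramidite (axis and amine of unlike configuration, enantiomer that furnishes F6) in toluene at −30 °C, giving isopropenylzinc (3R)-3-(prop-1-en-2-yl)cyclopent-1-en-1-olate F6. F6 is trapped with Me3SiOTf and trimethyl{[(3R)-3-(prop-1-en-2-yl)cyclopent-1-en-1-yl]oxy}silane F7 is isolated. MeLi in THF then releases lithium (3R)-3-(prop-1-en-2-yl)cyclopent-1-en-1-olate F8, which is alkylated with 2 (DMPU, −78 °C) to 4.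

Further compounds
F1 | step 6 | ethyl (E)-3-ethoxypent-2-enoate | CC/C(OCC)=C\C(=O)OCC
F2 | step 6 | (E)-3-ethoxypent-2-enoic acid | CC/C(OCC)=C\C(=O)O
F3 | step 6 | (E)-3-ethoxypent-2-enoyl chloride | CC/C(OCC)=C\C(=O)Cl
F4 | step 9 | sodium phenoxide of 22 | C=C(C)[C@@H]1CC[C@@](C)(O[Si](CC)(CC)CC)[C@H]1Cc1c(O[Na])c(C)c(OCC)c(C(=O)C(C)C)c1O[Si](C(C)C)(C(C)C)C(C)C
F5 | step 9 | quaternary-centre epimer of 23 | C=C(C)[C@@H]1CC[C@@](C)(O[Si](CC)(CC)CC)[C@H]1CC1=C(O[Si](C(C)C)(C(C)C)C(C)C)C(C(=O)C(C)C)=C(OCC)[C@@](C)(CC=C(C)C)C1=O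
F6 | step 1 | isopropenylzinc (3R)-3-(prop-1-en-2-yl)cyclopent-1-en-1-olate | C=C(C)[C@@H]1CCC(O[Zn]C(C)=C)=C1
F7 | step 1 | trimethyl{[(3R)-3-(prop-1-en-2-yl)cyclopent-1-en-1-yl]oxy}silane | C=C(C)[C@@H]1CCC(O[Si](C)(C)C)=C1
F8 | step 1 | lithium (3R)-3-(prop-1-en-2-yl)cyclopent-1-en-1-olate | C=C(C)[C@@H]1CCC(O[Li])=C1
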